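The route rests on cutting the C1–C2 bond of the cyclohexenone ring (C1 carbinol, C2 CHOAc, C3 CHOBz, C4=C5, C6 ketone, C7 the CH2OBz carbon). C1(OH)–C6(=O) is a tertiary α-ketol, so the six-membered ring is the acyloin isomer of a 1-acylcyclopent-2-en-1-ol. One chelate-controlled α-ketol shift inserts the side-chain carbonyl carbon into the cyclopentene: C2 migrates from the carbinol carbon (future C6) to that carbonyl (future C1). This forms C1–C2, sets the quaternary C1 carbinol and places the new C6 ketone in conjugation with C4=C5. The precursor is a cis-fused cyclopentene acetonide carrying OH and COCH2OBz on one carbon, made by convex-face addition to a chiral-pool cyclopentenone. C3 is inverted later by Mitsunobu benzoylation.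

Key step: step 4

Assumption: enone 1 is taken as a catalogue chiral-pool building block in the (3aS,6aS) series, the mirror image of the D-ribose-derived enone. D-lyxose would give it by the sequence that leads from D-ribose to its antipode.

Step 1
Reactants: 1 (3aS,6aS)-2,2-dimethyl-3a,6a-dihydro-4H-cyclopenta[d][1,3]dioxol-4-one; 2 ethyl vinyl ether
Product: 4 (3aS,4R,6aS)-4-(1-ethoxyvinyl)-2,2-dimethyl-3a,6a-dihydro-4H-cyclopenta[d][1,3]dioxol-4-ol, via 1-ethoxyvinyllithium 3 (not isolated)
Conditions: 2, t-BuLi, THF, −78 → 0 °C; then 1, −78 °C; H2O quench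
Reagents that add atoms: none
Why: 1,2-addition of a hard α-alkoxyvinyllithium (acyl anion equivalent) to the enone carbonyl; the cis-fused acetonide blocks the concave face, so the C–C bond forms on the convex face and the new tertiary OH ends cis to the two acetonide oxygens (4R).

Step 2
Reactants: 4 (3aS,4R,6aS)-4-(1-ethoxyvinyl)-2,2-dimethyl-3a,6a-dihydro-4H-cyclopenta[d][1,3]dioxol-4-ol
Product: 5 2-bromo-1-[(3aS,4R,6aS)-4-hydroxy-2,2-dimethyl-3a,6a-dihydro-4H-cyclopenta[d][1,3]dioxol-4-yl]ethan-1-one
Conditions: NBS (1.0 equiv), THF/H2O 4:1, 0 °C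
Reagents that add atoms: N-bromosuccinimide O=C1CCC(=O)N1Br; water O
Why: Electrophilic bromohydration of the enol ether, by far the most electron-rich π bond present, gives a bromo-oxocarbenium ion that water should capture faster than any 1,2-shift, and the hemiketal loses ethanol to the α-bromo ketone without touching a stereocentre.

Step 3
Reactants: 5 2-bromo-1-[(3aS,4R,6aS)-4-hydroxy-2,2-dimethyl-3a,6a-dihydro-4H-cyclopenta[d][1,3]dioxol-4-yl]ethan-1-one
Product: 6 2-[(3aS,4R,6aS)-4-hydroxy-2,2-dimethyl-3a,6a-dihydro-4H-cyclopenta[d][1,3]dioxol-4-yl]-2-oxoethyl benzoate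
Conditions: PhCO2K, DMF, 0 °C → rt
Reagents that add atoms: potassium benzoate [K+].[O-]C(=O)c1ccccc1
Why: SN2 displacement of a primary α-keto bromide by a weakly basic carboxylate, fast enough at or below room temperature that the tertiary alcohol, the acetonide and the carbinol stereocentre are left alone.

Step 4
Reactants: 6 2-[(3aS,4R,6aS)-4-hydroxy-2,2-dimethyl-3a,6a-dihydro-4H-cyclopenta[d][1,3]dioxol-4-yl]-2-oxoethyl benzoate
Product: 7 [(3aS,4S,7aS)-4-hydroxy-2,2-dimethyl-5-oxo-3a,4,5,7a-tetrahydro-1,3-benzodioxol-4-yl]methyl benzoate (1S,2S,3S in target numbering; C1–OH and both acetonide oxygens on one face)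
Conditions: Sc(OTf)3 (10 mol %), 2,6-di-tert-butylpyridine (20 mol %), 4 Å MS, ClCH2CH2Cl, 70 °C
Reagents that add atoms: none
Why: Sc(III) ties the tertiary hydroxyl and the side-chain carbonyl of 6 into a five-membered chelate with the two oxygens syn-periplanar, the two ring bonds of the carbinol carbon then stand above and below the carbonyl plane, and the bond to the oxygen-bearing sp3 ring carbon (future C2) shifts with retention to the carbonyl carbon (future C1) while the carbinol carbon becomes the C6 ketone. This is the α-ketol (acyloin) rearrangement in its ring-enlarging form, known for 1-acylcyclopentanols going to 2-hydroxy-2-substituted cyclohexanones and for the Lewis-acid D-homoannulation of 17-hydroxy-20-oxo steroids. The six-membered ring is not closed by an exo or endo cyclisation; it grows from the five-membered ring by a concerted 1,2-shift through a three-centre transition state that inserts one carbon between the old carbinol carbon and C2, the cis-fused dioxolane being carried along unchanged. C1, the only new stereocentre, is controlled by the carbinol configuration from step 1 together with the chelate: with the acyl group on the face opposite the acetonide and C=O syn to O–H, C2 reaches the carbonyl face that leaves the new C1–OH cis to the C2 oxygen and C7 trans to it (1S), whereas C2 and C3 keep their configuration. The step needs migration of the sp3 carbon rather than of the sp2 carbon C5, and this is secured by thermodynamics: α-ketol shifts are reversible, and only the sp3 shift gives a cyclohexenone whose ketone is conjugated with C4=C5, so that the non-conjugated isomer from a vinyl shift should drain back through 6. The acyl group disfavours ionisation of the tertiary allylic alcohol, and the hindered pyridine traps adventitious TfOH, which should keep acetonide and benzoate in place.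

Step 5
Reactants: 7 [(3aS,4S,7aS)-4-hydroxy-2,2-dimethyl-5-oxo-3a,4,5,7a-tetrahydro-1,3-benzodioxol-4-yl]methyl benzoate
Product: 8 [(1S,2S,3S)-1,2,3-trihydroxy-6-oxocyclohex-4-en-1-yl]methyl benzoate (all three hydroxyls cis)
Conditions: TFA/H2O 4:1, 0 °C → rt
Reagents that add atoms: none
Why: Acid-catalysed hydrolysis of the isopropylidene ketal; benzoate, enone and tertiary α-ketol should tolerate cold aqueous TFA, and no C–O bond at a stereocentre is broken.

Step 6
Reactants: 8 [(1S,2S,3S)-1,2,3-trihydroxy-6-oxocyclohex-4-en-1-yl]methyl benzoate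
Product: 9 zeylenone, [(1S,2S,3R)-3-(benzoyloxy)-1,2-dihydroxy-6-oxocyclohex-4-en-1-yl]methyl benzoate
Conditions: PhCO2H (1.2 equiv), PPh3, DIAD, THF, −20 → 0 °C
Reagents that add atoms: benzoic acid OC(=O)c1ccccc1
Why: Mitsunobu reaction: the allylic C3–OH is the only hydroxyl that is both accessible and SN2-active (C2–OH is flanked by the quaternary C1, C1–OH is tertiary, and the neighbouring oxygens are syn to the leaving group and cannot displace it), so benzoate should enter from the opposite face with inversion to 3R, trans to the C2 oxygen.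

Step 7
Reactants: 9 zeylenone
Product: 10 2-O-acetylzeylenone, [(1S,2S,3R)-2-acetoxy-3-(benzoyloxy)-1-hydroxy-6-oxocyclohex-4-en-1-yl]methyl benzoate
Conditions: Ac2O (1.5 equiv), pyridine, CH2Cl2, 0 °C
Reagents that add atoms: acetic anhydride CC(=O)OC(C)=O
Why: Chemoselective O-acetylation (nucleophilic acyl substitution) of the only secondary alcohol; without DMAP the tertiary C1–OH should not react, and the mild base leaves the γ-acyloxy enone and all stereocentres intact.

Compound list
1 | (3aS,6aS)-2,2-dimethyl-3a,6a-dihydro-4H-cyclopenta[d][1,3]dioxol-4-one, i.e. (4S,5S)-4,5-O-isopropylidenecyclopent-2-enone | O=C1C=C[C@@H]2OC(C)(C)O[C@H]12 | starting material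
2 | ethyl vinyl ether | C=COCC | starting material
3 | 1-ethoxyvinyllithium | [Li]C(=C)OCC | intermediate
4 | (3aS,4R,6aS)-4-(1-ethoxyvinyl)-2,2-dimethyl-3a,6a-dihydro-4H-cyclopenta[d][1,3]dioxol-4-ol (OH cis to the acetonide oxygens) | CCOC(=C)[C@@]1(O)C=C[C@@H]2OC(C)(C)O[C@H]12 | intermediate
5 | 2-bromo-1-[(3aS,4R,6aS)-4-hydroxy-2,2-dimethyl-3a,6a-dihydro-4H-cyclopenta[d][1,3]dioxol-4-yl]ethan-1-one | O=C(CBr)[C@@]1(O)C=C[C@@H]2OC(C)(C)O[C@H]12 | intermediate
6 | 2-[(3aS,4R,6aS)-4-hydroxy-2,2-dimethyl-3a,6a-dihydro-4H-cyclopenta[d][1,3]dioxol-4-yl]-2-oxoethyl benzoate | O=C(COC(=O)c1ccccc1)[C@@]1(O)C=C[C@@H]2OC(C)(C)O[C@H]12 | intermediate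
7 | [(3aS,4S,7aS)-4-hydroxy-2,2-dimethyl-5-oxo-3a,4,5,7a-tetrahydro-1,3-benzodioxol-4-yl]methyl benzoate | O=C1C=C[C@@H]2OC(C)(C)O[C@@H]2[C@@]1(O)COC(=O)c1ccccc1 | intermediate
8 | [(1S,2S,3S)-1,2,3-trihydroxy-6-oxocyclohex-4-en-1-yl]methyl benzoate | O=C1C=C[C@H](O)[C@H](O)[C@@]1(O)COC(=O)c1ccccc1 | intermediate
9 | zeylenone, [(1S,2S,3R)-3-(benzoyloxy)-1,2-dihydroxy-6-oxocyclohex-4-en-1-yl]methyl benzoate | O=C1C=C[C@@H](OC(=O)c2ccccc2)[C@H](O)[C@@]1(O)COC(=O)c1ccccc1 | intermediate
10 | 2-O-acetylzeylenone | CC(=O)O[C@H]1[C@H](OC(=O)c2ccccc2)C=CC(=O)[C@]1(O)COC(=O)c1ccccc1 | target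

Total step count: 7. Longest linear sequence: 7 steps (from 1).

Steps most likely to fail

1. Step 4.
- Risk: migration of the sp2 ring carbon may be kinetically faster. Equilibration to the conjugated enone may then be too slow to finish before acetonide loss or benzoyl transfer sets in.
- Risk: incomplete chelation would erode the facial control at C1.
- Fallback, from 4 back to 7: the shift is run on an ester-free substrate under stoichiometric aluminium alkoxide chelation, where forcing equilibration is tolerated.
- Enol ether 4 is oxidised with dimethyldioxirane (Rubottom-type oxidation, aqueous work-up) to the dihydroxy ketone F1.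
- TBSCl/imidazole protects the primary hydroxyl to give the primary silyl ether F2.
- Al(Ot-Bu)3 in refluxing toluene should convert F2 into the ring-enlarged silyl ether F3.
- HF·pyridine frees the ring-enlarged diol F4.
- BzCl/pyridine at 0 °C benzoylates only the primary hydroxyl to give 7.

2. Step 6.
- Risk: the cis-2,3-diol may be engaged as a dioxaphosphorane with loss of regiocontrol.
- Risk: the oxyphosphonium group may leave by E2 elimination towards C2 instead of being displaced.
- Fallback, from 8 back to 9: activation and displacement are separated.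
- SOCl2/Et3N closes the two secondary hydroxyls to the cyclic sulfite F5.
- RuCl3 (cat.)/NaIO4 oxidises it to the cyclic sulfate F6.
- Caesium benzoate in DMF opens F6 by SN2 at the allylic C3 with inversion to the C2 hydrogen sulfate F7.
- Catalytic H2SO4 in wet THF hydrolyses the sulfate ester to 9.

3. Step 2.
- Risk: a premature, kinetically controlled 1,2-shift within the bromo-oxocarbenium ion.
- Risk: bromination of the ring alkene may compete with capture by water.
- Fallback, from 4 back to 6, without halogen: oxalic acid in wet THF hydrolyses the enol ether to the methyl ketone F8.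
- N-methyl-O-benzoylhydroxylamine hydrochloride in DMSO at rt then condenses with the ketone.
- A [3,3]-sigmatropic shift of the derived N-vinyl species delivers benzoate to the only enolisable carbon, giving 6 directly.

Further compounds
F1 | step 4 | 2-hydroxy-1-[(3aS,4R,6aS)-4-hydroxy-2,2-dimethyl-3a,6a-dihydro-4H-cyclopenta[d][1,3]dioxol-4-yl]ethan-1-one | O=C(CO)[C@@]1(O)C=C[C@@H]2OC(C)(C)O[C@H]12
F2 | step 4 | 2-(tert-butyldimethylsilyloxy)-1-[(3aS,4R,6aS)-4-hydroxy-2,2-dimethyl-3a,6a-dihydro-4H-cyclopenta[d][1,3]dioxol-4-yl]ethan-1-one | O=C(CO[Si](C)(C)C(C)(C)C)[C@@]1(O)C=C[C@@H]2OC(C)(C)O[C@H]12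
F3 | step 4 | (3aS,4S,7aS)-4-[(tert-butyldimethylsilyloxy)methyl]-4-hydroxy-2,2-dimethyl-3a,7a-dihydro-1,3-benzodioxol-5(4H)-one | O=C1C=C[C@@H]2OC(C)(C)O[C@@H]2[C@@]1(O)CO[Si](C)(C)C(C)(C)C
F4 | step 4 | (3aS,4S,7aS)-4-hydroxy-4-(hydroxymethyl)-2,2-dimethyl-3a,7a-dihydro-1,3-benzodioxol-5(4H)-one | O=C1C=C[C@@H]2OC(C)(C)O[C@@H]2[C@@]1(O)CO
F5 | step 6 | 2,3-O-cyclic sulfite of 8 (mixture at sulfur) | O=C1C=C[C@@H]2OS(=O)O[C@@H]2[C@@]1(O)COC(=O)c1ccccc1
F6 | step 6 | 2,3-O-cyclic sulfate of 8 | O=C1C=C[C@@H]2OS(=O)(=O)O[C@@H]2[C@@]1(O)COC(=O)c1ccccc1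
F7 | step 6 | zeylenone 2-O-hydrogen sulfate | O=C1C=C[C@@H](OC(=O)c2ccccc2)[C@H](OS(=O)(=O)O)[C@@]1(O)COC(=O)c1ccccc1
F8 | step 2 | 1-[(3aS,4R,6aS)-4-hydroxy-2,2-dimethyl-3a,6a-dihydro-4H-cyclopenta[d][1,3]dioxol-4-yl]ethan-1-one | CC(=O)[C@@]1(O)C=C[C@@H]2OC(C)(C)O[C@H]12
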